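The dawn and midnight runs, at the same temperature, lose J at 0.174 /min and 0.222 /min up to their first readings, faster in midnight, which differs from dawn in its larger charges of both G and X and in its later first reading.

| setting | dawn | dusk | midnight | north-west | south-east | north-east | north | west |
|---|---|---|---|---|---|---|---|---|
| J | 20 mM | 20 mM | 20 mM | 20 mM | 20 mM | 20 mM | 20 mM | 20 mM |
| X | 2.5 equiv (fed, over 4.0 min) | 2.5 equiv (fed, over 4.0 min) | 2.9 equiv (fed, over 4.0 min) | 2.50 equiv (fed, over 4.0 min) | 3.80 equiv (fed, over 4.0 min) | 2.50 equiv (fed, over 4.0 min) | 1.20 equiv (fed, over 4.0 min) | 2.50 equiv (fed, over 2.5 min) |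
| G | 6.4 mM | 24 mM | 10 mM | 10.0 mM | 5.00 mM | 10.0 mM | 10.0 mM | 20.0 mM |
| temperature | 65 °C | 100 °C | 65 °C | 90 °C | 130 °C | 70 °C | 120 °C | 90 °C |
| remark | run made earlier; the fed solution adds 0.10 times the starting volume | run made earlier; the fed solution adds 0.10 times the starting volume | run made earlier; the fed solution adds 0.10 times the starting volume | the fed solution adds 0.10 times the starting volume | the fed solution adds 0.10 times the starting volume | the fed solution adds 0.10 times the starting volume | the fed solution adds 0.10 times the starting volume | the fed solution adds 0.10 times the starting volume |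
| time |  |  |  | 6.0 min | 6.0 min | 6.0 min | 6.0 min | 6.0 min |

dawn run (percent of the J charged)

| time / min | D / % | J / % |
|---|---|---|
| 0.833 | 0.1 | 86.5 |
| 1.50 | 0 | 78.3 |
| 5.00 | 3.6 | 51.8 |
| 10.0 | 11.4 | 32.7 |

dusk run (percent of the J charged)

| time / s | D / % | J / % |
|---|---|---|
| 15.0 | 0 | 20.3 |
| 40.0 | 1.8 | 1.5 |
| 80.0 | 6.8 | 0.5 |
| 120 | 12.8 | 0 |

midnight run (percent of the J charged)

| time / min | D / % | J / % |
|---|---|---|
| 1.33 | 0.3 | 74.4 |
| 3.00 | 1.1 | 56.5 |
| 6.00 | 4.8 | 37.3 |
| 10.0 | 11.8 | 25.0 |

(each reading ± 0.3 percentage points)

- in percentages every species weighs as the J in it: one E counts as two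
- charges are per starting volume, the dose included; the dosed solution carries all of it
- steps that have been proposed: J -> L; X + L -> D; J + L -> E; J + G -> Z

* the flasks by amount of D, in percent of the J charged, highest first, at 6.0 min (north-west / south-east / north-east / north / west)
* the amount of D, in percent of the J charged of the flask you put first, at 6.0 min
* the amount of D, in percent of the J charged of the flask you put last, at 6.0 min

Each Z takes one J and one G, so the balance of G gives the G allowance, defined as G charged over J charged: the ceiling on the fraction of J that can leave as Z. In south-east, where G is the limiting reagent of that exit, the allowance is 25.0%, which keeps at least 75.0% of the J out of Z. North-west has 50.0% and west, at the same temperature but with a shorter feed, 100%, twice as much, so the ceiling on Z stands higher in west. It bounds Z, not D, and therefore gives no figure for D.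

The forecast gives figures: south-east > north > north-west > west > north-east, with 95% for the first flask and 9% for the last, reasoning for south-east that “almost all J becomes L, and excess X finishes it”.

The flasks give south-east > north > north-west > west > north-east, with south-east at 76.0% and north-east at 8.85%. Beside D, at 6.00 min, south-east holds E at 12.4% and Z at 11.7%, which is 46.8% of its allowance, with 53.4% of its G left.

    J → L (k = 0.0150 /s, Ea = 110 kJ/mol)
    X + L → D (k = 0.190 /M/s, Ea = 71.0 kJ/mol)
    J + L → E (k = 0.430 /M/s, Ea = 77.0 kJ/mol)
    J + G → Z (k = 2.00 /M/s, Ea = 72.0 kJ/mol)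
    (constants at 90 °C)

North-east, with its allowance of 50.0%, holds Z at 40.5% at 6.00 min, with 19.0% of its G left. Its neighbour keeps the same G and the same equivalents of X but starts from 5.0 mM of J, which raises the allowance to 200%. There Z reaches 59.3% of the J charged, which is 29.6% of the allowance, and 70.4% of the G is left. D in that neighbour stands at 2.56%, against 8.85% in north-east, with L at 23.1%.

The numbers in the tables stem from a simulated flask on assumed constants; the scatter is artificial.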